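**Retrosynthetic overview**
- The strategy rests on the C11–C12 bond of the cyclopentane (ring atoms C8–C12). C11 is the carbinol carbon, C12 carries C13, the two are vicinal and trans, and both can be written as acceptor carbons (aldehyde at C11, vinyl sulfone C12=C13) that a one-electron reductant joins.
- Disconnections, last to first: C5=C6 (Wittig on a lactol); C13=C14 (Julia–Lythgoe olefination of the ring CH2SO2Ph with a C14–C20 α-silyloxy aldehyde); C11–C12 (ketyl addition to the vinyl sulfone); C8–C9 (anti allylboration).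
- Rings: the cyclopentane, the only ring of the target, is closed in the key step. A γ-lactone/lactol across C6–O–C9 is formed later only as a temporary carrier for the upper chain.
- The C15 and C19 carbinols come from two enantiopure epoxides joined through a dithiane carbon (C17).

Key step: step 9

Remark on the chemistry: carbons carry prostanoic acid numbers (C1 carboxyl to C20 methyl); PMB = 4-methoxybenzyl, TBS = tert-butyldimethylsilyl, Bpin = 4,4,5,5-tetramethyl-1,3,2-dioxaborolan-2-yl. The (R)-phosphoric acid in step 5 is chosen on the assumption that it sends the allyl group to the Re face of this aliphatic aldehyde, as it does with simple aldehydes; otherwise its antipode is used.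

**Route**

Step 1
Reactants: 1 but-3-yn-1-ol
Product: 2 1-[(but-3-yn-1-yloxy)methyl]-4-methoxybenzene
Conditions: NaH, PMBCl, Bu4NI (cat.), THF/DMF, 0 °C to rt
Reagents that add atoms: 4-methoxybenzyl chloride, COc1ccc(CCl)cc1
Why: Williamson etherification of the primary alkoxide with a benzylic chloride is reliable, and the PMB ether masks the C6 oxygen until the oxidative release in step 17.

Step 2
Reactants: 2 1-[(but-3-yn-1-yloxy)methyl]-4-methoxybenzene
Product: 3 2-{(1E)-4-[(4-methoxybenzyl)oxy]but-1-en-1-yl}-4,4,5,5-tetramethyl-1,3,2-dioxaborolane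
Conditions: HBpin, Cp2Zr(H)Cl (5 mol%), Et3N (10 mol%), neat, 60 °C
Reagents that add atoms: pinacolborane, CC1(C)OBOC1(C)C
Why: Zirconium-catalysed syn hydroboration of a terminal alkyne puts boron on the terminal carbon and should give only the (E)-alkenylboronate, which fixes the geometry that later becomes the C8/C9 relationship.

Step 3
Reactants: 3 2-{(1E)-4-[(4-methoxybenzyl)oxy]but-1-en-1-yl}-4,4,5,5-tetramethyl-1,3,2-dioxaborolane
Product: 5 2-{(2E)-5-[(4-methoxybenzyl)oxy]pent-2-en-1-yl}-4,4,5,5-tetramethyl-1,3,2-dioxaborolane, via chloromethyl boronate complex 4 (not isolated)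
Conditions: BrCH2Cl, n-BuLi, THF, −78 °C to rt
Reagents that add atoms: bromochloromethane, ClCBr
Why: Matteson homologation, in which LiCH2Cl made in situ adds to boron and the alkenyl group migrates 1,2 with loss of chloride, inserts one CH2 with retention of the (E)-geometry and gives the γ-substituted allylboronate.

Step 4
Reactants: 6 3,3-diethoxypropan-1-ol
Product: 7 3,3-diethoxypropanal
Conditions: (COCl)2, DMSO, CH2Cl2, −78 °C; Et3N, −78 to 0 °C
Reagents that add atoms: none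
Why: Swern oxidation under non-acidic conditions should convert the primary alcohol into the aldehyde without touching the diethyl acetal, and the aldehyde is used at once because it loses ethanol on storage.

Step 5
Reactants: 5 2-{(2E)-5-[(4-methoxybenzyl)oxy]pent-2-en-1-yl}-4,4,5,5-tetramethyl-1,3,2-dioxaborolane; 7 3,3-diethoxypropanal
Product: 9 (3S,4R)-1,1-diethoxy-4-{2-[(4-methoxybenzyl)oxy]ethyl}hex-5-en-3-ol, via borate ester 8 (not isolated)
Conditions: (R)-TRIP [(R)-3,3'-bis(2,4,6-triisopropylphenyl)-1,1'-binaphthyl-2,2'-diyl hydrogen phosphate] (5 mol%), 5 (1.2 equiv), 4 Å MS, toluene, −30 °C; aq. NaHCO3 work-up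
Reagents that add atoms: none
Why: Chiral phosphoric acid-catalysed allylboration through a closed six-membered chair transition state, in which the (E)-boronate geometry gives the anti C8/C9 pair and the acid, hydrogen-bonded to a boronate oxygen and the formyl hydrogen, directs attack to the Re face of the aldehyde, should set C9 as S and C8 as R.

Step 6
Reactants: 9 (3S,4R)-1,1-diethoxy-4-{2-[(4-methoxybenzyl)oxy]ethyl}hex-5-en-3-ol
Product: 10 (3R,4S)-6,6-diethoxy-4-[(4-methoxybenzyl)oxy]-3-{2-[(4-methoxybenzyl)oxy]ethyl}hex-1-ene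
Conditions: NaH, PMBCl, Bu4NI (cat.), DMF, 0 °C to rt
Reagents that add atoms: 4-methoxybenzyl chloride, COc1ccc(CCl)cc1
Why: Williamson etherification of the secondary alkoxide is compatible with the base-stable acetal, and a benzyl-type ether is put on C9 because its oxygen can bind samarium in step 9 and leaves together with the C6 PMB group in step 17.

Step 7
Reactants: 10 (3R,4S)-6,6-diethoxy-4-[(4-methoxybenzyl)oxy]-3-{2-[(4-methoxybenzyl)oxy]ethyl}hex-1-ene; 11 phenyl vinyl sulfone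
Product: 12 (1E,3R,4S)-6,6-diethoxy-4-[(4-methoxybenzyl)oxy]-3-{2-[(4-methoxybenzyl)oxy]ethyl}-1-(phenylsulfonyl)hex-1-ene
Conditions: second-generation Hoveyda–Grubbs catalyst RuCl2(H2IMes)(=CH-C6H4-2-OiPr) (5–10 mol%), 11 (3 equiv), CH2Cl2, 40 °C
Reagents that add atoms: none
Why: Olefin cross-metathesis of a terminal alkene with the non-dimerising, electron-poor vinyl sulfone should give the (E)-vinyl sulfone with loss of ethylene, the acetal and the ethers being inert to the ruthenium carbene.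

Step 8
Reactants: 12 (1E,3R,4S)-6,6-diethoxy-4-[(4-methoxybenzyl)oxy]-3-{2-[(4-methoxybenzyl)oxy]ethyl}-1-(phenylsulfonyl)hex-1-ene
Product: 13 (3S,4R,5E)-3-[(4-methoxybenzyl)oxy]-4-{2-[(4-methoxybenzyl)oxy]ethyl}-6-(phenylsulfonyl)hex-5-enal
Conditions: PPTS (cat.), acetone/H2O, 40 °C
Reagents that add atoms: water, O
Why: Mild acid-catalysed acetal hydrolysis should free the C11 aldehyde while the PMB ethers and the vinyl sulfone are stable to pyridinium tosylate, and the β-alkoxy aldehyde is taken on without storage to avoid β-elimination.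

Step 9
Reactants: 13 (3S,4R,5E)-3-[(4-methoxybenzyl)oxy]-4-{2-[(4-methoxybenzyl)oxy]ethyl}-6-(phenylsulfonyl)hex-5-enal
Product: 14 (1R,2R,3R,4S)-4-[(4-methoxybenzyl)oxy]-3-{2-[(4-methoxybenzyl)oxy]ethyl}-2-[(phenylsulfonyl)methyl]cyclopentan-1-ol
Conditions: SmI2 (2.5 equiv), MeOH (5 equiv), THF, −78 to −40 °C, slow addition of 13
Reagents that add atoms: none
Why: SmI2 transfers one electron to the C11 aldehyde and the samarium ketyl adds to C12, the β-carbon of the (E)-vinyl sulfone, after which the α-sulfonyl radical at C13 takes a second electron and is protonated by MeOH, so that the phenylsulfonylmethyl group is kept for step 15. The closest known reaction type is the SmI2-promoted ketyl–olefin cyclisation of aldehydes onto tethered enoates and vinyl sulfones, which gives trans-2-substituted cyclopentanols. The cyclopentane (C8–C9–C10–C11–C12) closes in the 5-exo-trig mode through a chair-like transition state. C12 is set by the allylic centre C8, whose hydrogen eclipses the alkene while the CH2CH2OPMB arm sits pseudo-equatorial, so that C13 should end trans to this arm. C11 is set by the ketyl oxygen, which points away from the sulfonylalkene (hydroxyl trans to C13) and is at the same time bridged through samarium to the C9 ether oxygen, which holds the C9 and C11 oxygens on one face. The step needs one of four diastereomers (C9–O, C11–O and the C8 arm on one face, C13 on the other) and cyclisation in preference to pinacol coupling or plain reduction; the cis C8/C9 pair from step 5 and a coordinating benzyl-type ether in place of a silyl ether at C9 make the three control elements agree, and the fast addition of the ketyl to the electron-poor alkene under slow addition of 13 secures the chemoselectivity.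

Step 10
Reactants: 14 (1R,2R,3R,4S)-4-[(4-methoxybenzyl)oxy]-3-{2-[(4-methoxybenzyl)oxy]ethyl}-2-[(phenylsulfonyl)methyl]cyclopentan-1-ol
Product: 15 tert-butyl{[(1R,2R,3R,4S)-4-[(4-methoxybenzyl)oxy]-3-{2-[(4-methoxybenzyl)oxy]ethyl}-2-[(phenylsulfonyl)methyl]cyclopentyl]oxy}dimethylsilane
Conditions: TBSOTf, 2,6-lutidine, CH2Cl2, −78 to 0 °C
Reagents that add atoms: tert-butyldimethylsilyl triflate, CC(C)(C)[Si](C)(C)OS(=O)(=O)C(F)(F)F
Why: Silylation of the hindered secondary C11 alcohol with the silyl triflate removes the only acidic OH before the sulfone is metalated.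

Step 11
Reactants: 16 2-(tert-butyldimethylsilyl)-1,3-dithiane; 17 (R)-propylene oxide; 18 (S)-benzyl glycidyl ether
Product: 22 (2S)-1-(benzyloxy)-3-{2-[(2R)-2-(tert-butyldimethylsilyloxy)propyl]-1,3-dithian-2-yl}propan-2-ol, via lithiated silyl dithiane 19 (not isolated), via lithium alkoxide 20 (not isolated), via silyloxy lithiodithiane 21 (not isolated)
Conditions: t-BuLi, Et2O, −78 to −45 °C; 17, −78 to −25 °C; then 18, HMPA, THF, −78 °C to rt
Reagents that add atoms: none
Why: Three-component dithiane linchpin coupling by anion relay, in which the lithiated silyl dithiane opens (R)-propylene oxide at CH2, HMPA triggers the 1,4-Brook rearrangement that moves silicon to the C19 oxygen and regenerates a dithiane anion, and this anion opens the glycidyl ether at CH2, should deliver both carbinol centres (C19 R, C15 S) unchanged from the epoxides.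

Step 12
Reactants: 22 (2S)-1-(benzyloxy)-3-{2-[(2R)-2-(tert-butyldimethylsilyloxy)propyl]-1,3-dithian-2-yl}propan-2-ol
Product: 23 2-[(2S)-3-(benzyloxy)-2-(tert-butyldimethylsilyloxy)propyl]-2-[(2R)-2-(tert-butyldimethylsilyloxy)propyl]-1,3-dithiane
Conditions: TBSOTf, 2,6-lutidine, CH2Cl2, 0 °C
Reagents that add atoms: tert-butyldimethylsilyl triflate, CC(C)(C)[Si](C)(C)OS(=O)(=O)C(F)(F)F
Why: Standard silylation of the free secondary C15 hydroxyl gives the same protecting group on C15 and C19.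

Step 13
Reactants: 23 2-[(2S)-3-(benzyloxy)-2-(tert-butyldimethylsilyloxy)propyl]-2-[(2R)-2-(tert-butyldimethylsilyloxy)propyl]-1,3-dithiane
Product: 24 (2S,6R)-2,6-bis(tert-butyldimethylsilyloxy)heptan-1-ol
Conditions: Raney Ni (W-2), H2 (1 atm), EtOH, 60 °C
Reagents that add atoms: none
Why: Raney nickel hydrogenolysis should cleave both C–S bonds of the dithiane to leave the C17 methylene and also remove the O-benzyl group, while the silyl ethers and the two carbinol centres are not affected.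

Step 14
Reactants: 24 (2S,6R)-2,6-bis(tert-butyldimethylsilyloxy)heptan-1-ol
Product: 25 (2S,6R)-2,6-bis(tert-butyldimethylsilyloxy)heptanal
Conditions: DMP, NaHCO3, CH2Cl2, 0 °C to rt
Reagents that add atoms: none
Why: Dess–Martin oxidation under buffered conditions should give the α-silyloxy aldehyde without epimerising C15, and the aldehyde is used directly.

Step 15
Reactants: 15 tert-butyl{[(1R,2R,3R,4S)-4-[(4-methoxybenzyl)oxy]-3-{2-[(4-methoxybenzyl)oxy]ethyl}-2-[(phenylsulfonyl)methyl]cyclopentyl]oxy}dimethylsilane; 25 (2S,6R)-2,6-bis(tert-butyldimethylsilyloxy)heptanal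
Product: 28 β-acetoxy sulfone (15 bearing at C13 the chain CH(OAc)–CH(OTBS)–(CH2)3–CH(OTBS)–CH3; 15S,19R; C13/C14 diastereomer mixture), via lithiated sulfone 26 (not isolated), via lithium alkoxide adduct 27 (not isolated)
Conditions: n-BuLi, THF, −78 °C; 25, −78 °C; Ac2O, −78 °C to rt
Reagents that add atoms: acetic anhydride, CC(=O)OC(C)=O
Why: In the first stage of the Julia–Lythgoe olefination the α-sulfonyl carbanion at C13 adds to the aldehyde carbon C14 and the alkoxide is trapped as its acetate before it can revert, the C13/C14 diastereomer mixture being of no consequence.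

Step 16
Reactants: 28 β-acetoxy sulfone
Product: 29 tert-butyl{[(1R,2R,3R,4S)-2-[(1E,3S,7R)-3,7-bis(TBSO)oct-1-en-1-yl]-4-(PMBO)-3-[2-(PMBO)ethyl]cyclopentyl]oxy}dimethylsilane
Conditions: Na(Hg) (6%), Na2HPO4, MeOH/THF, −20 °C
Reagents that add atoms: none
Why: In the reductive elimination stage of the Julia–Lythgoe olefination electron transfer expels benzenesulfinate and acetate through an intermediate that equilibrates before elimination, so the more stable (E)-C13=C14 alkene should form whatever the adduct stereochemistry, with C12 and C15 untouched.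

Step 17
Reactants: 29 (13E)-alkene bis-PMB ether
Product: 30 (1S,2R,3R,4R)-3-[(1E,3S,7R)-3,7-bis(TBSO)oct-1-en-1-yl]-4-(TBSO)-2-(2-hydroxyethyl)cyclopentan-1-ol
Conditions: DDQ (3 equiv), CH2Cl2/pH 7 buffer, 0 °C
Reagents that add atoms: none
Why: Oxidative PMB ether cleavage by DDQ should release the C6 and C9 hydroxyls in one operation while the silyl ethers and the disubstituted alkene stay inert.

Step 18
Reactants: 30 C6,C9-diol
Product: 31 (3aR,4R,5R,6aS)-4-[(1E,3S,7R)-3,7-bis(TBSO)oct-1-en-1-yl]-5-(TBSO)hexahydro-2H-cyclopenta[b]furan-2-one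
Conditions: TEMPO (cat.), PhI(OAc)2 (3 equiv), CH2Cl2, rt
Reagents that add atoms: none
Why: In this oxidative lactonisation of a 1,4-diol the oxoammonium oxidant attacks the primary C6 alcohol selectively, the aldehyde is captured by the cis C9 hydroxyl as a five-membered lactol, and the lactol is oxidised on to the cis-fused γ-lactone.

Step 19
Reactants: 31 γ-lactone
Product: 32 (3aR,4R,5R,6aS)-4-[(1E,3S,7R)-3,7-bis(TBSO)oct-1-en-1-yl]-5-(TBSO)hexahydro-2H-cyclopenta[b]furan-2-ol (anomer mixture)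
Conditions: DIBAL-H (i-Bu2AlH), CH2Cl2, −78 °C
Reagents that add atoms: none
Why: Partial reduction of a γ-lactone with DIBAL-H stops at the tetrahedral aluminium hemiacetal at low temperature and should give the lactol on work-up.

Step 20
Reactants: 32 lactol; 33 (4-carboxybutyl)triphenylphosphonium bromide
Product: 35 (5Z,9S,11R,13E,15S,19R)-9-hydroxy-11,15,19-tris(TBSO)prosta-5,13-dienoic acid, via phosphorus ylide 34 (not isolated)
Conditions: 33, KOtBu, THF, 0 °C to rt; then 32
Reagents that add atoms: none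
Why: Wittig olefination of the open hydroxy aldehyde form of the lactol with the unstabilised ylide should give the (Z)-C5=C6 alkene under kinetic control and free the C9 hydroxyl.

Step 21
Reactants: 35 tris-TBS acid
Product: 36 19(R)-hydroxy prostaglandin F2α
Conditions: HF·pyridine, MeCN, 0 °C to rt
Reagents that add atoms: none
Why: Global desilylation by fluoride should cleave the three secondary silyl ethers and release the C11, C15 and C19 hydroxyls under conditions that leave the allylic alcohol and both alkenes intact.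

**Compound list**

1 | but-3-yn-1-ol | C#CCCO | starting material
2 | 1-[(but-3-yn-1-yloxy)methyl]-4-methoxybenzene | C#CCCOCc1ccc(OC)cc1 | intermediate
3 | 2-{(1E)-4-[(4-methoxybenzyl)oxy]but-1-en-1-yl}-4,4,5,5-tetramethyl-1,3,2-dioxaborolane | COc1ccc(COCC/C=C/B2OC(C)(C)C(C)(C)O2)cc1 | intermediate
4 | lithium (chloromethyl)boronate complex of 3 | [Li+].COc1ccc(COCC/C=C/[B-]2(CCl)OC(C)(C)C(C)(C)O2)cc1 | intermediate
5 | 2-{(2E)-5-[(4-methoxybenzyl)oxy]pent-2-en-1-yl}-4,4,5,5-tetramethyl-1,3,2-dioxaborolane | COc1ccc(COCC/C=C/CB2OC(C)(C)C(C)(C)O2)cc1 | intermediate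
6 | 3,3-diethoxypropan-1-ol | CCOC(CCO)OCC | starting material
7 | 3,3-diethoxypropanal | CCOC(CC=O)OCC | intermediate
8 | O-Bpin borate ester of 9 | C=C[C@@H](CCOCc1ccc(OC)cc1)[C@@H](OB1OC(C)(C)C(C)(C)O1)CC(OCC)OCC | intermediate
9 | (3S,4R)-1,1-diethoxy-4-{2-[(4-methoxybenzyl)oxy]ethyl}hex-5-en-3-ol | C=C[C@@H](CCOCc1ccc(OC)cc1)[C@@H](O)CC(OCC)OCC | intermediate
10 | (3R,4S)-6,6-diethoxy-4-[(4-methoxybenzyl)oxy]-3-{2-[(4-methoxybenzyl)oxy]ethyl}hex-1-ene | C=C[C@@H](CCOCc1ccc(OC)cc1)[C@@H](OCc1ccc(OC)cc1)CC(OCC)OCC | intermediate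
11 | phenyl vinyl sulfone | C=CS(=O)(=O)c1ccccc1 | starting material
12 | (1E,3R,4S)-6,6-diethoxy-4-[(4-methoxybenzyl)oxy]-3-{2-[(4-methoxybenzyl)oxy]ethyl}-1-(phenylsulfonyl)hex-1-ene | O=S(=O)(c1ccccc1)/C=C/[C@@H](CCOCc1ccc(OC)cc1)[C@@H](OCc1ccc(OC)cc1)CC(OCC)OCC | intermediate
13 | (3S,4R,5E)-3-[(4-methoxybenzyl)oxy]-4-{2-[(4-methoxybenzyl)oxy]ethyl}-6-(phenylsulfonyl)hex-5-enal | O=S(=O)(c1ccccc1)/C=C/[C@@H](CCOCc1ccc(OC)cc1)[C@@H](OCc1ccc(OC)cc1)CC=O | intermediate
14 | (1R,2R,3R,4S)-4-[(4-methoxybenzyl)oxy]-3-{2-[(4-methoxybenzyl)oxy]ethyl}-2-[(phenylsulfonyl)methyl]cyclopentan-1-ol | O=S(=O)(c1ccccc1)C[C@@H]1[C@@H](CCOCc2ccc(OC)cc2)[C@@H](OCc2ccc(OC)cc2)C[C@H]1O | intermediate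
15 | tert-butyl{[(1R,2R,3R,4S)-4-[(4-methoxybenzyl)oxy]-3-{2-[(4-methoxybenzyl)oxy]ethyl}-2-[(phenylsulfonyl)methyl]cyclopentyl]oxy}dimethylsilane | O=S(=O)(c1ccccc1)C[C@@H]1[C@@H](CCOCc2ccc(OC)cc2)[C@@H](OCc2ccc(OC)cc2)C[C@H]1O[Si](C)(C)C(C)(C)C | intermediate
16 | 2-(tert-butyldimethylsilyl)-1,3-dithiane | CC(C)(C)[Si](C)(C)C1SCCCS1 | starting material
17 | (R)-propylene oxide | C[C@@H]1CO1 | starting material
18 | (S)-benzyl glycidyl ether | C1[C@H](O1)COCc2ccccc2 | starting material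
19 | 2-lithio-2-(tert-butyldimethylsilyl)-1,3-dithiane | [Li]C1([Si](C)(C)C(C)(C)C)SCCCS1 | intermediate
20 | lithium (2R)-1-[2-(tert-butyldimethylsilyl)-1,3-dithian-2-yl]propan-2-olate | C[C@@H](O[Li])CC1([Si](C)(C)C(C)(C)C)SCCCS1 | intermediate
21 | 2-lithio-2-[(2R)-2-(tert-butyldimethylsilyloxy)propyl]-1,3-dithiane | C[C@@H](O[Si](C)(C)C(C)(C)C)CC1([Li])SCCCS1 | intermediate
22 | (2S)-1-(benzyloxy)-3-{2-[(2R)-2-(tert-butyldimethylsilyloxy)propyl]-1,3-dithian-2-yl}propan-2-ol | C[C@@H](O[Si](C)(C)C(C)(C)C)CC1(C[C@H](O)COCc2ccccc2)SCCCS1 | intermediate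
23 | 2-[(2S)-3-(benzyloxy)-2-(tert-butyldimethylsilyloxy)propyl]-2-[(2R)-2-(tert-butyldimethylsilyloxy)propyl]-1,3-dithiane | C[C@@H](O[Si](C)(C)C(C)(C)C)CC1(C[C@H](O[Si](C)(C)C(C)(C)C)COCc2ccccc2)SCCCS1 | intermediate
24 | (2S,6R)-2,6-bis(tert-butyldimethylsilyloxy)heptan-1-ol | C[C@@H](O[Si](C)(C)C(C)(C)C)CCC[C@H](O[Si](C)(C)C(C)(C)C)CO | intermediate
25 | (2S,6R)-2,6-bis(tert-butyldimethylsilyloxy)heptanal | C[C@@H](O[Si](C)(C)C(C)(C)C)CCC[C@H](O[Si](C)(C)C(C)(C)C)C=O | intermediate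
26 | C13-lithiated sulfone 15 | [Li]C(S(=O)(=O)c1ccccc1)[C@@H]1[C@@H](CCOCc2ccc(OC)cc2)[C@@H](OCc2ccc(OC)cc2)C[C@H]1O[Si](C)(C)C(C)(C)C | intermediate
27 | lithium C14-alkoxide of the sulfone–aldehyde adduct (C13/C14 mixture) | C[C@@H](O[Si](C)(C)C(C)(C)C)CCC[C@H](O[Si](C)(C)C(C)(C)C)C(O[Li])C(S(=O)(=O)c1ccccc1)[C@@H]1[C@@H](CCOCc2ccc(OC)cc2)[C@@H](OCc2ccc(OC)cc2)C[C@H]1O[Si](C)(C)C(C)(C)C | intermediate
28 | C14-acetoxy C13-phenylsulfonyl adduct (15S,19R; C13/C14 mixture) | C[C@@H](O[Si](C)(C)C(C)(C)C)CCC[C@H](O[Si](C)(C)C(C)(C)C)C(OC(C)=O)C(S(=O)(=O)c1ccccc1)[C@@H]1[C@@H](CCOCc2ccc(OC)cc2)[C@@H](OCc2ccc(OC)cc2)C[C@H]1O[Si](C)(C)C(C)(C)C | intermediate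
29 | tert-butyl{[(1R,2R,3R,4S)-2-[(1E,3S,7R)-3,7-bis(TBSO)oct-1-en-1-yl]-4-(PMBO)-3-[2-(PMBO)ethyl]cyclopentyl]oxy}dimethylsilane | C[C@@H](O[Si](C)(C)C(C)(C)C)CCC[C@H](O[Si](C)(C)C(C)(C)C)/C=C/[C@@H]1[C@@H](CCOCc2ccc(OC)cc2)[C@@H](OCc2ccc(OC)cc2)C[C@H]1O[Si](C)(C)C(C)(C)C | intermediate
30 | (1S,2R,3R,4R)-3-[(1E,3S,7R)-3,7-bis(TBSO)oct-1-en-1-yl]-4-(TBSO)-2-(2-hydroxyethyl)cyclopentan-1-ol | C[C@@H](O[Si](C)(C)C(C)(C)C)CCC[C@H](O[Si](C)(C)C(C)(C)C)/C=C/[C@@H]1[C@@H](CCO)[C@@H](O)C[C@H]1O[Si](C)(C)C(C)(C)C | intermediate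
31 | (3aR,4R,5R,6aS)-4-[(1E,3S,7R)-3,7-bis(TBSO)oct-1-en-1-yl]-5-(TBSO)hexahydro-2H-cyclopenta[b]furan-2-one | C[C@@H](O[Si](C)(C)C(C)(C)C)CCC[C@H](O[Si](C)(C)C(C)(C)C)/C=C/[C@@H]1[C@H]2CC(=O)O[C@H]2C[C@H]1O[Si](C)(C)C(C)(C)C | intermediate
32 | (3aR,4R,5R,6aS)-4-[(1E,3S,7R)-3,7-bis(TBSO)oct-1-en-1-yl]-5-(TBSO)hexahydro-2H-cyclopenta[b]furan-2-ol (anomer mixture) | C[C@@H](O[Si](C)(C)C(C)(C)C)CCC[C@H](O[Si](C)(C)C(C)(C)C)/C=C/[C@@H]1[C@H]2CC(O)O[C@H]2C[C@H]1O[Si](C)(C)C(C)(C)C | intermediate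
33 | (4-carboxybutyl)triphenylphosphonium bromide | OC(=O)CCCC[P+](c1ccccc1)(c1ccccc1)c1ccccc1.[Br-] | starting material
34 | potassium 5-(triphenylphosphoranylidene)pentanoate | [K+].[O-]C(=O)CCCC=P(c1ccccc1)(c1ccccc1)c1ccccc1 | intermediate
35 | (5Z,9S,11R,13E,15S,19R)-9-hydroxy-11,15,19-tris(TBSO)prosta-5,13-dienoic acid | C[C@@H](O[Si](C)(C)C(C)(C)C)CCC[C@H](O[Si](C)(C)C(C)(C)C)/C=C/[C@@H]1[C@@H](C/C=C\CCCC(=O)O)[C@@H](O)C[C@H]1O[Si](C)(C)C(C)(C)C | intermediate
36 | 19(R)-hydroxy prostaglandin F2α = (5Z,9S,11R,13E,15S,19R)-9,11,15,19-tetrahydroxyprosta-5,13-dienoic acid | C[C@@H](O)CCC[C@H](O)/C=C/[C@@H]1[C@@H](C/C=C\CCCC(=O)O)[C@@H](O)C[C@H]1O | target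

**Step count and risks**

Total step count: 21. Longest linear sequence: 16 steps (1–3, 5–10, 15–21); steps 4 and 11–14 are side branches.

Steps most likely to fail:

Step 9. The ketyl may be reduced on to the alcohol or couple with a second ketyl before it cyclises, or the closure may bring C13 onto the face of the C8 arm (poor facial selectivity at C12). The fallback forms the same C11–C12 bond by an intramolecular nitrile oxide–alkene cycloaddition; it sets out from 10 and comes back at 14. Acetal hydrolysis of 10 (PPTS, acetone/H2O) gives (3S,4R)-3-[(4-methoxybenzyl)oxy]-4-{2-[(4-methoxybenzyl)oxy]ethyl}hex-5-enal F1, and NH2OH·HCl in pyridine converts it into the oxime F2. NaOCl in CH2Cl2 at 0 °C generates the nitrile oxide, which adds to the terminal alkene to give the cyclopentane-fused isoxazoline F3, with C13 expected anti to the C8 arm. Raney Ni/H2 with B(OH)3 in MeOH/H2O cleaves the N–O bond and hydrolyses the imine to the β-hydroxy ketone F4. Me4NBH(OAc)3 in MeCN/AcOH delivers hydride from the hydroxymethyl face (hydroxyl-directed reduction) and gives the trans diol F5. PhSSPh/Bu3P converts the primary alcohol selectively into the phenyl sulfide F6, and (NH4)6Mo7O24/H2O2 in EtOH oxidises the sulfide to sulfone 14.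

Step 7. The allylically branched alkene may enter the metathesis cycle so slowly that catalyst decomposition outruns turnover. The fallback builds the vinyl sulfone by carbonyl olefination; it sets out from 10 and comes back at 12. Oxidative cleavage of the vinyl group (OsO4 cat., NaIO4, 2,6-lutidine, dioxane/H2O) gives (2S,3S)-5,5-diethoxy-3-[(4-methoxybenzyl)oxy]-2-{2-[(4-methoxybenzyl)oxy]ethyl}pentanal F7. A Horner–Wadsworth–Emmons reaction of F7 with diethyl [(phenylsulfonyl)methyl]phosphonate under mild conditions (LiCl, DBU, MeCN, 0 °C), chosen to spare the α-centre and the β-ether, gives the (E)-vinyl sulfone 12.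

Step 15. The hindered C13 carbanion may deprotonate the α-silyloxy aldehyde or the adduct may revert before acetylation, with epimerisation at C15. The fallback replaces aldehyde addition by an irreversible acylation; it sets out from 25 (with 15) and comes back at 28. Pinnick oxidation of 25 (NaClO2, NaH2PO4, 2-methyl-2-butene) gives (2S,6R)-2,6-bis(tert-butyldimethylsilyloxy)heptanoic acid F8, and TMSCHN2 gives its methyl ester F9. Two equivalents of lithiated sulfone 26 are acylated by F9 to give the β-keto sulfone F10, which NaBH4 reduces to the β-hydroxy sulfone F11. Acetylation of F11 (Ac2O, DMAP, pyridine) gives 28.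

**Further compounds**

F1 | step 9 | (3S,4R)-3-[(4-methoxybenzyl)oxy]-4-{2-[(4-methoxybenzyl)oxy]ethyl}hex-5-enal | C=C[C@@H](CCOCc1ccc(OC)cc1)[C@@H](OCc1ccc(OC)cc1)CC=O
F2 | step 9 | oxime of F1 | C=C[C@@H](CCOCc1ccc(OC)cc1)[C@@H](OCc1ccc(OC)cc1)CC=NO
F3 | step 9 | (3aR,4R,5S)-5-[(4-methoxybenzyl)oxy]-4-{2-[(4-methoxybenzyl)oxy]ethyl}-3a,4,5,6-tetrahydro-3H-cyclopenta[c]isoxazole | O1N=C2C[C@H](OCc3ccc(OC)cc3)[C@H](CCOCc3ccc(OC)cc3)[C@H]2C1
F4 | step 9 | (2S,3R,4S)-2-(hydroxymethyl)-4-[(4-methoxybenzyl)oxy]-3-{2-[(4-methoxybenzyl)oxy]ethyl}cyclopentan-1-one | OC[C@@H]1[C@@H](CCOCc2ccc(OC)cc2)[C@@H](OCc2ccc(OC)cc2)CC1=O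
F5 | step 9 | (1R,2S,3R,4S)-2-(hydroxymethyl)-4-[(4-methoxybenzyl)oxy]-3-{2-[(4-methoxybenzyl)oxy]ethyl}cyclopentan-1-ol | OC[C@@H]1[C@@H](CCOCc2ccc(OC)cc2)[C@@H](OCc2ccc(OC)cc2)C[C@H]1O
F6 | step 9 | (1R,2R,3R,4S)-4-[(4-methoxybenzyl)oxy]-3-{2-[(4-methoxybenzyl)oxy]ethyl}-2-[(phenylsulfanyl)methyl]cyclopentan-1-ol | c1ccccc1SC[C@@H]1[C@@H](CCOCc2ccc(OC)cc2)[C@@H](OCc2ccc(OC)cc2)C[C@H]1O
F7 | step 7 | (2S,3S)-5,5-diethoxy-3-[(4-methoxybenzyl)oxy]-2-{2-[(4-methoxybenzyl)oxy]ethyl}pentanal | O=C[C@@H](CCOCc1ccc(OC)cc1)[C@@H](OCc1ccc(OC)cc1)CC(OCC)OCC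
F8 | step 15 | (2S,6R)-2,6-bis(tert-butyldimethylsilyloxy)heptanoic acid | C[C@@H](O[Si](C)(C)C(C)(C)C)CCC[C@H](O[Si](C)(C)C(C)(C)C)C(=O)O
F9 | step 15 | methyl (2S,6R)-2,6-bis(tert-butyldimethylsilyloxy)heptanoate | C[C@@H](O[Si](C)(C)C(C)(C)C)CCC[C@H](O[Si](C)(C)C(C)(C)C)C(=O)OC
F10 | step 15 | C14-oxo C13-phenylsulfonyl coupling product (β-keto sulfone; C13 mixture) | C[C@@H](O[Si](C)(C)C(C)(C)C)CCC[C@H](O[Si](C)(C)C(C)(C)C)C(=O)C(S(=O)(=O)c1ccccc1)[C@@H]1[C@@H](CCOCc2ccc(OC)cc2)[C@@H](OCc2ccc(OC)cc2)C[C@H]1O[Si](C)(C)C(C)(C)C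
F11 | step 15 | C14-hydroxy C13-phenylsulfonyl coupling product (β-hydroxy sulfone; C13/C14 mixture) | C[C@@H](O[Si](C)(C)C(C)(C)C)CCC[C@H](O[Si](C)(C)C(C)(C)C)C(O)C(S(=O)(=O)c1ccccc1)[C@@H]1[C@@H](CCOCc2ccc(OC)cc2)[C@@H](OCc2ccc(OC)cc2)C[C@H]1O[Si](C)(C)C(C)(C)C
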